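The three forms of the catalyst always add up to the catalyst charged, and spent salt formed always equals substrate converted plus the fresh carrier standing.

substrate 0.33 M (fed, over 4.0 min); salt in the second phase 0.396 M; spent carrier 6.6 mM; time 10 h; volume of the second phase over the first 0.50

    spent carrier + salt in the second phase ⇌ fresh carrier + spent salt in the second phase (K1 = 3.0, k1 = 25.5 M⁻¹ s⁻¹)
    substrate + fresh carrier → target + spent carrier (k2 = 0.299 M⁻¹ s⁻¹)
    target ⇌ isomer of the product (K3 = 0.85, k3 = 8.95 × 10⁻⁴ s⁻¹)
    spent carrier → spent catalyst (k4 = 0.00244 s⁻¹)

- in the second phase: salt in the second phase, spent salt in the second phase; everything else is in the first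
- charges count per volume of the first phase; a concentration in a rate is the amount of a species over the volume of its own phase; every rate counts per litre of the first phase
- run time (flask): 10 h

1. conversion of substrate at 10 h
2. amount of target at 10 h, in percent of the substrate charged
3. amount of isomer of the product at 10 h, in percent of the substrate charged

The ladder below gives half-lives, fastest first, with salt and substrate at their full charges.

| Rung | Half-life |
|---|---|
| spent carrier takes up salt | 0.0343 s |
| fresh carrier meets substrate | 7.02 s |
| spent carrier dies | 4.73 min |
| target and isomer relax | 5.93 min |

The shuttle is far faster than the turnover, so fresh over spent carrier follows the shuttle equilibrium constant times salt over spent salt, a pre-equilibrium. Relaxation is far shorter than the 10 h run, so the product splits between target and isomer by the constant 0.85.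

Dividing the dying rate by the rate of conversion removes time. Let f be substrate converted and s substrate left, as fractions of its charge, and y salt left on the same scale, starting from ρ = 1.20. The fresh carrier standing is small, 2.00% of the substrate charge at most, so spent salt is taken as f. Catalyst lost per substrate converted is then f/(B s y). Here B is the catalyst budget: the second step's constant times the shuttle equilibrium constant times the catalyst charge, over the dying constant. It is 2.43.

Summed up, the budget used is S = (ρ ln(y/ρ) − ln s)/(ρ − 1), and in this reckoning conversion stops when S reaches B. Taking the substrate as charged at once, S is 2.21 at 85.7% conversion and 2.56 at 87.5%. Interpolating, this reckoning gives 86.8%, with target 46.9% and isomer 39.9%.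

The forecast gives 86.4%, 46.7% and 39.7%, reasoning that “the carrier lost per unit of substrate converted does not depend on time”. Its conversion lies a little below this reckoning's.

The simulation gives 86.4%, 46.7% and 39.7%.

In this flask spent catalyst stands at 100% at 10.0 h, and S at the conversion reached is 2.34 against a budget of 2.43. In the flask charged with 0.0040 M of spent carrier the budget is 1.47, and S at its conversion of 79.7% is 1.43.

Its constants were set for the occasion; the result is computed.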